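**Plan**
Retrosynthesis: the O8 isovalerate and the C11=C13 methylene come off first. The ring-cis C1=C10 double bond is then traced back to an eleven-membered cyclic sulfone with SO2 between C1 and C10. The sulfide is cut at S–C1 (thiolate alkylation) and S–C10 (thia-Michael), then at C8–C9 (ketone from an acyl chloride and an alkenylzirconocene), C6–C7 (aldol, which also delivers the lactone) and C3–C4 (Suzuki).
Feature used: in the cyclodeca-1,5-diene ring, C1 and C10 are olefinic carbons flanked by the ring CH2 groups C2 and C9. They can therefore be the α and α′ carbons of a thiacycloundecane 1,1-dioxide, which loses SO2 (Ramberg–Bäcklund) and contracts from eleven to ten ring atoms.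
Forward order: C1–C6/C15 chloro-enal; γ-lactone (O, C6, C7, C11, C12) by aldol–lactonisation; C8–C10/C14 side chain; sulfur on C10; C8 carbinol; eleven-membered thiacycle; sulfone; ten-membered carbocycle; C13 methylene; ester; deprotection.
Stereochemistry: C6 and C7 come from the (S)-4-benzyloxazolidinone syn-aldol. C8 comes from Felkin–Anh hydride delivery reinforced by the (S)-CBS catalyst. The C4=C5 geometry comes from directed trans-hydroalumination/iodination and a stereoretentive Suzuki coupling, and the C1=C10 geometry from the cis-fused episulfone.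

Key step: step 15

Remarks on the chemistry:
- Locants are germacrane locants of the target: ring C1–C10, C14 on C10, C15 on C4, C11–C13 the lactone carbons, lactone oxygen on C6, ester oxygen on C8.
- Both ring double bonds are cis within the ring (C3/C6 and C2/C9 on the same side); by CIP they are E because of the CH2O substituents.
- C10 is formed as both epimers in step 10 and ceases to be a stereocentre in step 15. It is written without descriptor in 23–30, as are C1 in 30 and C11 in 34 and 35.
- PMB = 4-methoxybenzyl, TIPS = triisopropylsilyl.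

**Step 1**
Reactants: 1 but-2-yne-1,4-diol (excess), 2 4-methoxybenzyl chloride
Product: 3 4-[(4-methoxybenzyl)oxy]but-2-yn-1-ol
Conditions: NaH (1 equiv), n-Bu4NI (cat.), THF/DMF, 0 °C → rt
Reagents that add atoms: none
Why: Williamson etherification; the excess of diol should hold bis-alkylation down.

**Step 2**
Reactants: 3
Product: 5 (2Z)-3-iodo-4-[(4-methoxybenzyl)oxy]but-2-en-1-ol, via vinylalanate 4 (not isolated)
Conditions: Red-Al, THF, 0 °C; then I2, THF, −78 → 0 °C
Reagents that add atoms: iodine, II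
Why: Hydroxyl-directed trans-hydroalumination of a propargylic alcohol (hydride to C5, aluminium to C4 in a five-membered alkoxyaluminate) followed by iodinolysis with retention should place iodine on C4 cis to C6.

**Step 3**
Reactants: 5, 6 allyloxytrimethylsilane
Product: 8 (2E)-3-{[(4-methoxybenzyl)oxy]methyl}hex-2-ene-1,6-diol, via B-alkyl-9-BBN 7 (not isolated)
Conditions: 6, 9-BBN, THF, 0 °C → rt; then 5, Pd(dppf)Cl2 (5 mol %), AsPh3, Cs2CO3, DMF/H2O, rt; K2CO3, MeOH work-up
Reagents that add atoms: none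
Why: Anti-Markovnikov hydroboration and B-alkyl Suzuki–Miyaura coupling with retention should put C3 cis to C6; the trimethylsilyl ether is cleaved in the basic methanolic work-up.

**Step 4**
Reactants: 8
Product: 9 (2E)-6-hydroxy-3-{[(4-methoxybenzyl)oxy]methyl}hex-2-enal
Conditions: activated MnO2, CH2Cl2, rt
Reagents that add atoms: none
Why: MnO2 oxidises only the allylic alcohol; 9 is used at once so that oxa-Michael closure of the free hydroxyl onto C4 has little time.

**Step 5**
Reactants: 9
Product: 10 (2E)-6-chloro-3-{[(4-methoxybenzyl)oxy]methyl}hex-2-enal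
Conditions: PPh3 and NCS (premixed), CH2Cl2, −20 → 0 °C
Reagents that add atoms: N-chlorosuccinimide, O=C1CCC(=O)N1Cl
Why: Appel-type chlorination of the primary alcohol by the preformed chlorophosphonium salt; no free phosphine or base is present that could isomerise the enal.

**Step 6**
Reactants: 11 (S)-4-benzyl-1,3-oxazolidin-2-one, 12 methyl 4-chloro-4-oxobutanoate
Product: 13 methyl 4-[(4S)-4-benzyl-2-oxo-1,3-oxazolidin-3-yl]-4-oxobutanoate
Conditions: n-BuLi, THF, −78 °C; then 12, −78 → 0 °C
Reagents that add atoms: none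
Why: N-acylation of the lithiated oxazolidinone by the acid chloride.

**Step 7**
Reactants: 13, 10
Product: 16 (4S)-4-benzyl-3-{[(2R,3S)-2-[(1E)-5-chloro-2-{[(4-methoxybenzyl)oxy]methyl}pent-1-en-1-yl]-5-oxooxolan-3-yl]carbonyl}-1,3-oxazolidin-2-one, via boron enolate 14 (not isolated), via aldol hydroxy ester 15 (not isolated)
Conditions: n-Bu2BOTf, i-Pr2NEt, CH2Cl2, −78 → 0 °C; 10, −78 → 0 °C; pH 7 buffer, MeOH, H2O2; then PPTS (cat.), CH2Cl2, rt
Reagents that add atoms: none
Why: Evans syn-aldol reaction: the (Z)-boron enolate reacts through a Zimmerman–Traxler chair on the face away from the benzyl group to set C6 and C7, and the γ-hydroxy methyl ester should then close to the trans γ-lactone as in paraconic acid syntheses.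

**Step 8**
Reactants: 16
Product: 18 (2R,3S)-2-[(1E)-5-chloro-2-{[(4-methoxybenzyl)oxy]methyl}pent-1-en-1-yl]-5-oxooxolane-3-carboxylic acid, via lithium peroxycarboxylate 17 (not isolated)
Conditions: LiOH, H2O2, THF/H2O, 0 °C; Na2SO3; 1 M HCl to pH 2
Reagents that add atoms: hydrogen peroxide, OO
Why: Hydroperoxide cleavage of the exocyclic imide carbonyl (Evans); a lactone opened by hydroxide closes again on acidification because O6 is the only hydroxyl.

**Step 9**
Reactants: 18, 19 4-methoxybenzyl prop-2-yn-1-yl ether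
Product: 22 (4S,5R)-5-[(1E)-5-chloro-2-{[(4-methoxybenzyl)oxy]methyl}pent-1-en-1-yl]-4-{(2E)-4-[(4-methoxybenzyl)oxy]but-2-enoyl}oxolan-2-one, via acid chloride 20 (not isolated), via alkenylzirconocene 21 (not isolated)
Conditions: 18, 1-chloro-N,N,2-trimethylprop-1-en-1-amine, CH2Cl2, 0 °C → rt; 19, Cp2Zr(H)Cl, THF, rt; then both, CuBr·SMe2 (10 mol %), THF, 0 °C → rt
Reagents that add atoms: none
Why: syn-Hydrozirconation gives the (E)-alkenylzirconocene, and its copper-catalysed acylation by the acid chloride should give the (E)-enone under neutral conditions that spare the C7 stereocentre and the β-acyloxy ketone.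

**Step 10**
Reactants: 22
Product: 23 β-acetylthio ketone (22 with AcS on C10 and CH2 at C9; both C10 epimers)
Conditions: AcSH, Et3N (5 mol %), CH2Cl2, 0 °C
Reagents that add atoms: thioacetic S-acid, CC(=O)S
Why: Thia-Michael addition to the enone places sulfur on C10 under buffered conditions; the C10 configuration is of no consequence.

**Step 11**
Reactants: 23
Product: 24 (4R,5R)-4-{(1R)-3-(acetylsulfanyl)-1-hydroxy-4-[(4-methoxybenzyl)oxy]butyl}-5-[(1E)-5-chloro-2-{[(4-methoxybenzyl)oxy]methyl}pent-1-en-1-yl]oxolan-2-one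
Conditions: (S)-2-methyl-CBS-oxazaborolidine (20 mol %), catecholborane, toluene, −78 → −40 °C
Reagents that add atoms: none
Why: Corey–Bakshi–Shibata reduction; the (S)-catalyst (branched C7 as the large group) and Felkin–Anh attack anti to the C7–C6 bond both point to the 8R carbinol, and catecholborane at low temperature should leave thioester and lactone untouched.

**Step 12**
Reactants: 24
Product: 25 C8 triisopropylsilyl ether of 24
Conditions: TIPSOTf, 2,6-lutidine, CH2Cl2, 0 °C
Reagents that add atoms: triisopropylsilyl trifluoromethanesulfonate, CC(C)[Si](OS(=O)(=O)C(F)(F)F)(C(C)C)C(C)C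
Why: Silylation blocks O8 so that only O6 can lactonise in step 15; TIPS is chosen because it resists base-induced 1,3-migration.

**Step 13**
Reactants: 25
Product: 27 eleven-membered thiacycle (S between C1 and C10; trans-fused γ-lactone; C8-OTIPS; C14- and C15-OPMB), via thiol 26 (not isolated)
Conditions: H2NNH2·AcOH, DMF, 0 °C; then slow addition to Cs2CO3, NaI (cat.), DMF (2 mM), 45 °C
Reagents that add atoms: none
Why: Hydrazinolysis is selective for the thioester, and the caesium thiolate then alkylates C1 (iodide formed in situ) under high dilution, a caesium thiolate macrocyclisation.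

**Step 14**
Reactants: 27
Product: 28 thiacycle 1,1-dioxide (sulfone of 27)
Conditions: (NH4)6Mo7O24·4H2O (10 mol %), 30 % H2O2, EtOH, 0 °C → rt
Reagents that add atoms: hydrogen peroxide, OO
Why: Molybdate-catalysed oxidation of sulfide to sulfone, a method known to spare trisubstituted olefins and PMB ethers.

**Step 15**
Reactants: 28
Product: 33 ten-membered diene lactone (C1=C10 and C4=C5 ring-cis; C11 is CH2; C8-OTIPS; C14- and C15-OPMB), via hydroxy carboxylate 29 (not isolated), via bromo sulfone 30 (not isolated), via episulfone 31 (not isolated), via hydroxy acid 32 (not isolated)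
Conditions: KOH, t-BuOH/H2O, rt; then CBr2F2, KOH/Al2O3, t-BuOH/CH2Cl2, 5 °C → rt; 1 M HCl to pH 3; CSA (cat.), CH2Cl2, rt
Reagents that add atoms: none
Why: Ramberg–Bäcklund reaction in the one-flask Meyers–Chan form: hydroxide first opens the γ-lactone to carboxylate 29 (removing the only C–H more acidic than those next to sulfur), an α-sulfonyl carbanion (C1 or C10, either serves) takes Br+ from CBr2F2 to give 30, the α′-carbanion displaces bromide to give thiirane 1,1-dioxide 31, and cheletropic loss of SO2 leaves the C1=C10 double bond, so the eleven-membered ring contracts to the ten-membered carbocycle. The closest known reaction type is the Ramberg–Bäcklund ring contraction of cyclic sulfones to medium-ring cycloalkenes. The three-membered ring of 31 closes by 3-exo-tet attack on the C–Br carbon, the ten-membered ring arises by extrusion with C1–C10 as its only new bond, and the γ-lactone re-closes 5-exo-trig at O6 on acidification because O8 is silylated. No lasting stereocentre is created: C10 is destroyed, and C6, C7 and C8 carry no acidic hydrogen in 29. The step needs the ring-cis C1=C10 geometry and 1,3-closure in preference to loss of the C14 ether oxygen from the C10 carbanion; the first should follow from the kinetically preferred cis-fused episulfone under hydroxide conditions and from the strain of a trans olefin in a ring that already holds the cis C4=C5 bond, the second from bromide being a far better leaving group than an alkoxide, as in glycosyl sulfones with β-benzyloxy groups that undergo this reaction.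

**Step 16**
Reactants: 33
Product: 36 α-methylene lactone (33 with C11=C13H2), via Mannich base 34 (not isolated), via ammonium iodide 35 (not isolated)
Conditions: LDA, THF, −78 °C; Me2N=CH2+ I−, −78 → 0 °C; MeI, MeOH, rt; aq. NaHCO3, CH2Cl2, rt
Reagents that add atoms: N,N-dimethylmethyleneiminium iodide, C=[N+](C)C.[I-]
Why: Eschenmoser methylenation: the lactone enolate (the only enolisable carbonyl) is aminomethylated, and quaternisation and mild base elimination give the exocyclic methylene.

**Step 17**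
Reactants: 36
Product: 37 C8 alcohol (36 without TIPS)
Conditions: HF·pyridine, pyridine, THF, 0 °C → rt
Reagents that add atoms: none
Why: Buffered fluoride desilylation, which should spare the α-methylene lactone and the PMB ethers.

**Step 18**
Reactants: 37
Product: 38 C8 3-methylbutanoate (target as its 14,15-bis-PMB ether)
Conditions: 3-methylbutanoic anhydride, DMAP (cat.), Et3N, CH2Cl2, 0 °C → rt
Reagents that add atoms: 3-methylbutanoic anhydride, CC(C)CC(=O)OC(=O)CC(C)C
Why: DMAP-catalysed acylation of the only free hydroxyl.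

**Step 19**
Reactants: 38
Product: 39 target CNP0199826.1
Conditions: DDQ, CH2Cl2/pH 7 buffer, 0 °C
Reagents that add atoms: none
Why: Oxidative cleavage of both PMB ethers by DDQ under buffered conditions that the ester, the α-methylene lactone and the diene should tolerate.

**Compound list**
1 | but-2-yne-1,4-diol | OCC#CCO | starting material
2 | 4-methoxybenzyl chloride | COc1ccc(CCl)cc1 | starting material
3 | 4-[(4-methoxybenzyl)oxy]but-2-yn-1-ol | OCC#CCOCc1ccc(OC)cc1 | intermediate
4 | vinylalanate, sodium salt (Al bound to O6 and C4) | [Na+].COCCO[Al-]1(OCCOC)OC/C=C1/COCc1ccc(OC)cc1 | intermediate (not isolated)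
5 | (2Z)-3-iodo-4-[(4-methoxybenzyl)oxy]but-2-en-1-ol | OC/C=C(/COCc1ccc(OC)cc1)I | intermediate
6 | allyloxytrimethylsilane | C=CCO[Si](C)(C)C | starting material
7 | 9-[3-(trimethylsilyloxy)propyl]-9-borabicyclo[3.3.1]nonane | C[Si](C)(C)OCCCB1C2CCCC1CCC2 | intermediate (not isolated)
8 | (2E)-3-{[(4-methoxybenzyl)oxy]methyl}hex-2-ene-1,6-diol | OC/C=C(/COCc1ccc(OC)cc1)CCCO | intermediate
9 | (2E)-6-hydroxy-3-{[(4-methoxybenzyl)oxy]methyl}hex-2-enal | O=C/C=C(/COCc1ccc(OC)cc1)CCCO | intermediate
10 | (2E)-6-chloro-3-{[(4-methoxybenzyl)oxy]methyl}hex-2-enal | O=C/C=C(/COCc1ccc(OC)cc1)CCCCl | intermediate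
11 | (S)-4-benzyl-1,3-oxazolidin-2-one | O=C1N[C@@H](Cc2ccccc2)CO1 | starting material
12 | methyl 4-chloro-4-oxobutanoate | COC(=O)CCC(Cl)=O | starting material
13 | methyl 4-[(4S)-4-benzyl-2-oxo-1,3-oxazolidin-3-yl]-4-oxobutanoate | COC(=O)CCC(=O)N1[C@@H](Cc2ccccc2)COC1=O | intermediate
14 | (Z)-dibutylboron enolate of 13 | CCCCB(CCCC)O/C(=C\CC(=O)OC)N1[C@@H](Cc2ccccc2)COC1=O | intermediate (not isolated)
15 | syn-aldol hydroxy ester (3S,4R in the nonenoate chain) | COC(=O)C[C@@H]([C@H](O)/C=C(/COCc1ccc(OC)cc1)CCCCl)C(=O)N1[C@@H](Cc2ccccc2)COC1=O | intermediate (not isolated)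
16 | trans-lactone imide (2R,3S in the oxolane) | O=C1O[C@H](/C=C(/COCc2ccc(OC)cc2)CCCCl)[C@@H](C(=O)N2[C@@H](Cc3ccccc3)COC2=O)C1 | intermediate
17 | lithium peroxycarboxylate of 18 | O=C1O[C@H](/C=C(/COCc2ccc(OC)cc2)CCCCl)[C@@H](C(=O)O[O-])C1.[Li+] | intermediate (not isolated)
18 | (2R,3S)-2-[(1E)-5-chloro-2-{[(4-methoxybenzyl)oxy]methyl}pent-1-en-1-yl]-5-oxooxolane-3-carboxylic acid | O=C1O[C@H](/C=C(/COCc2ccc(OC)cc2)CCCCl)[C@@H](C(=O)O)C1 | intermediate
19 | 4-methoxybenzyl prop-2-yn-1-yl ether | C#CCOCc1ccc(OC)cc1 | starting material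
20 | acid chloride of 18 | O=C1O[C@H](/C=C(/COCc2ccc(OC)cc2)CCCCl)[C@@H](C(Cl)=O)C1 | intermediate (not isolated)
21 | (E)-[3-(4-methoxybenzyloxy)prop-1-enyl]zirconocene chloride | Cl[Zr](/C=C/COCc1ccc(OC)cc1)(C1C=CC=C1)C1C=CC=C1 | intermediate (not isolated)
22 | (4S,5R)-enone lactone | O=C1O[C@H](/C=C(/COCc2ccc(OC)cc2)CCCCl)[C@@H](C(=O)/C=C/COCc2ccc(OC)cc2)C1 | intermediate
23 | β-acetylthio ketone (C10 epimers) | O=C1O[C@H](/C=C(/COCc2ccc(OC)cc2)CCCCl)[C@@H](C(=O)CC(SC(C)=O)COCc2ccc(OC)cc2)C1 | intermediate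
24 | (8R)-alcohol | O=C1O[C@H](/C=C(/COCc2ccc(OC)cc2)CCCCl)[C@@H]([C@H](O)CC(SC(C)=O)COCc2ccc(OC)cc2)C1 | intermediate
25 | C8 TIPS ether | O=C1O[C@H](/C=C(/COCc2ccc(OC)cc2)CCCCl)[C@@H]([C@H](O[Si](C(C)C)(C(C)C)C(C)C)CC(SC(C)=O)COCc2ccc(OC)cc2)C1 | intermediate
26 | C10 thiol | O=C1O[C@H](/C=C(/COCc2ccc(OC)cc2)CCCCl)[C@@H]([C@H](O[Si](C(C)C)(C(C)C)C(C)C)CC(S)COCc2ccc(OC)cc2)C1 | intermediate (not isolated)
27 | eleven-membered thiacycle | C1C(=O)O[C@@H]2/C=C(/COCc3ccc(OC)cc3)CCCSC(COCc3ccc(OC)cc3)C[C@@H](O[Si](C(C)C)(C(C)C)C(C)C)[C@@H]12 | intermediate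
28 | thiacycle 1,1-dioxide | C1C(=O)O[C@@H]2/C=C(/COCc3ccc(OC)cc3)CCCS(=O)(=O)C(COCc3ccc(OC)cc3)C[C@@H](O[Si](C(C)C)(C(C)C)C(C)C)[C@@H]12 | intermediate
29 | potassium hydroxy carboxylate (lactone of 28 opened) | O[C@@H]1/C=C(/COCc2ccc(OC)cc2)CCCS(=O)(=O)C(COCc2ccc(OC)cc2)C[C@@H](O[Si](C(C)C)(C(C)C)C(C)C)[C@H]1CC(=O)[O-].[K+] | intermediate (not isolated)
30 | C1-bromo sulfone | O[C@@H]1/C=C(/COCc2ccc(OC)cc2)CCC(Br)S(=O)(=O)C(COCc2ccc(OC)cc2)C[C@@H](O[Si](C(C)C)(C(C)C)C(C)C)[C@H]1CC(=O)[O-].[K+] | intermediate (not isolated)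
31 | cis-fused episulfone (one of the two cis isomers shown) | O[C@@H]1/C=C(/COCc2ccc(OC)cc2)CC[C@H]2[C@](COCc3ccc(OC)cc3)(S2(=O)=O)C[C@@H](O[Si](C(C)C)(C(C)C)C(C)C)[C@H]1CC(=O)[O-].[K+] | intermediate (not isolated)
32 | ten-membered hydroxy acid | O[C@@H]1/C=C(/COCc2ccc(OC)cc2)CC/C=C(/COCc2ccc(OC)cc2)C[C@@H](O[Si](C(C)C)(C(C)C)C(C)C)[C@H]1CC(=O)O | intermediate (not isolated)
33 | ten-membered diene lactone | C1C(=O)O[C@@H]2/C=C(/COCc3ccc(OC)cc3)CC/C=C(/COCc3ccc(OC)cc3)C[C@@H](O[Si](C(C)C)(C(C)C)C(C)C)[C@@H]12 | intermediate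
34 | C11 dimethylaminomethyl lactone (Mannich base) | CN(C)CC1C(=O)O[C@@H]2/C=C(/COCc3ccc(OC)cc3)CC/C=C(/COCc3ccc(OC)cc3)C[C@@H](O[Si](C(C)C)(C(C)C)C(C)C)[C@@H]12 | intermediate (not isolated)
35 | trimethylammonium iodide of 34 | [I-].C[N+](C)(C)CC1C(=O)O[C@@H]2/C=C(/COCc3ccc(OC)cc3)CC/C=C(/COCc3ccc(OC)cc3)C[C@@H](O[Si](C(C)C)(C(C)C)C(C)C)[C@@H]12 | intermediate (not isolated)
36 | α-methylene lactone, C8-OTIPS | C=C1C(=O)O[C@@H]2/C=C(/COCc3ccc(OC)cc3)CC/C=C(/COCc3ccc(OC)cc3)C[C@@H](O[Si](C(C)C)(C(C)C)C(C)C)[C@@H]12 | intermediate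
37 | α-methylene lactone, C8-OH | C=C1C(=O)O[C@@H]2/C=C(/COCc3ccc(OC)cc3)CC/C=C(/COCc3ccc(OC)cc3)C[C@@H](O)[C@@H]12 | intermediate
38 | C8 3-methylbutanoate, 14,15-bis-PMB ether | C=C1C(=O)O[C@@H]2/C=C(/COCc3ccc(OC)cc3)CC/C=C(/COCc3ccc(OC)cc3)C[C@@H](OC(=O)CC(C)C)[C@@H]12 | intermediate
39 | CNP0199826.1 | C=C1C(=O)O[C@@H]2/C=C(/CO)CC/C=C(/CO)C[C@@H](OC(=O)CC(C)C)[C@@H]12 | target

**Step count**
Total: 19 steps. Longest linear sequence: 18 steps (steps 1–5 and 7–19); step 6 is a one-step branch.

**Steps most likely to fail**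

1. Step 15. The C10 carbanion may expel the C14 ether oxygen (E1cB) or be brominated twice before the 1,3-closure, and the episulfone may open to the ring-trans olefin. The fallback is the epoxy-Ramberg–Bäcklund reaction, known for α,β-epoxy sulfones. It sets out from 28. LiHMDS (THF, −78 → 0 °C) is used to carry that elimination through on purpose and should give the exocyclic vinyl sulfone F1. Lithium tert-butyl peroxide (t-BuOOH, n-BuLi, THF, −20 °C) should epoxidise the electron-poor C10=C14 bond to the spiro epoxy sulfone F2. LiOt-Bu (THF, rt) then needs only the C1 carbanion, which opens the epoxide at C10 so that the C14 oxygen becomes the free hydroxyl, and loss of SO2 should give the ring-contracted allylic alcohol F3. 4-Methoxybenzyl trichloroacetimidate with La(OTf)3 (cat.) brings the sequence back to the route at 33.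

2. Step 13. Intermolecular S-alkylation to dimers and oligomers may outrun closure of the eleven-membered ring. The fallback closes the ring at S–C10 by a reversible thia-Michael addition and sets out from 18. KSAc (NaI cat., DMF, 40 °C) displaces the C1 chloride and gives the thioacetate acid F4. The conditions of step 9 with 19 give the thioacetate enone F5. K2CO3 in degassed MeOH/THF (1 mM, 0 °C, mild acid work-up) frees the C1 thiol, which adds to C10 within the molecule and should give the eleven-membered β-sulfanyl ketone F6 under thermodynamic control. The reduction of step 11 gives the ring alcohol F7, and TIPSOTf/2,6-lutidine brings the sequence back to the route at 27.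

3. Step 2. The vinylalanate may lose the β-(4-methoxybenzyl)oxide and give an allenyl alcohol before iodine is added. The fallback sets out from 3. Ruthenium-catalysed trans-hydrosilylation ([Cp*Ru(MeCN)3]PF6, BnMe2SiH, CH2Cl2, rt) should place silicon on C4, distal to the hydroxyl, and give the vinylsilane F8, which has no carbon–metal bond able to eliminate. Iododesilylation with NIS in (CF3)2CHOH, with retention, brings the sequence back to the route at 5.

**Further compounds**
F1 | step 15 | exocyclic vinyl sulfone (C10=C14H2) | C1C(=O)O[C@@H]2/C=C(/COCc3ccc(OC)cc3)CCCS(=O)(=O)C(=C)C[C@@H](O[Si](C(C)C)(C(C)C)C(C)C)[C@@H]12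
F2 | step 15 | spiro epoxy sulfone (oxirane C10–O–C14) | C1C(=O)O[C@@H]2/C=C(/COCc3ccc(OC)cc3)CCCS(=O)(=O)C3(CO3)C[C@@H](O[Si](C(C)C)(C(C)C)C(C)C)[C@@H]12
F3 | step 15 | ring-contracted C14 allylic alcohol | C1C(=O)O[C@@H]2/C=C(/COCc3ccc(OC)cc3)CC/C=C(/CO)C[C@@H](O[Si](C(C)C)(C(C)C)C(C)C)[C@@H]12
F4 | step 13 | C1 thioacetate acid | O=C1O[C@H](/C=C(/COCc2ccc(OC)cc2)CCCSC(C)=O)[C@@H](C(=O)O)C1
F5 | step 13 | C1 thioacetate enone | O=C1O[C@H](/C=C(/COCc2ccc(OC)cc2)CCCSC(C)=O)[C@@H](C(=O)/C=C/COCc2ccc(OC)cc2)C1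
F6 | step 13 | eleven-membered β-sulfanyl ketone (C8 ketone) | C1C(=O)O[C@@H]2/C=C(/COCc3ccc(OC)cc3)CCCSC(COCc3ccc(OC)cc3)CC(=O)[C@@H]12
F7 | step 13 | eleven-membered thiacycle C8 alcohol | C1C(=O)O[C@@H]2/C=C(/COCc3ccc(OC)cc3)CCCSC(COCc3ccc(OC)cc3)C[C@@H](O)[C@@H]12
F8 | step 2 | (2Z)-3-[benzyl(dimethyl)silyl]-4-[(4-methoxybenzyl)oxy]but-2-en-1-ol | OC/C=C(/COCc1ccc(OC)cc1)[Si](C)(C)Cc1ccccc1
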